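Anabsinthin is cut back, through its C10′–O–C4′ ether and its C2–C2′/C3–C5′ Diels–Alder bonds, to two copies of one guaianolide diene. The plan rests on disconnecting the bond C1–C5 shared by the five- and seven-membered rings of that monomer: it is a transannular bond of a ten-membered ring (C1–C10). The key step makes it by acid-triggered attack of the C1=C10 alkene on the 4,5-epoxide of 11β,13-dihydroparthenolide, a germacranolide that already holds the C6/C7 trans-lactone and the C11 methyl; both carbocycles and C5 are set at once. A β-epoxide then delivers the C10 oxygen and the cyclopentadiene.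

Key step: step 2

Remark: guaiane/germacrane numbering (C1–C15) is used throughout, primed numbers mark the half of the dimer that reacts as the diene, and α/β refer to the usual guaianolide drawing in which H-5 and H-7 are α and H-6 is β.

Step 1
Reactants: 1 parthenolide
Product: 2 11β,13-dihydroparthenolide (4α,5β-epoxy-11βH-germacr-1(10)E-en-12,6α-olide; 4R,5R,6S,7S,11S)
Conditions: NaBH4, MeOH, 0 °C
Reagents that add atoms: none
Why: Conjugate (1,4) hydride reduction of the α-methylene-γ-butyrolactone, in which the lactone enolate is protonated under equilibrating conditions so that the new C11 methyl lies α and trans to C8 on the lactone ring (11β-H, 11S), while the epoxide and the trisubstituted alkene are inert to borohydride.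

Step 2
Reactants: 2 11β,13-dihydroparthenolide
Product: 3 4α-hydroxy-5αH,11βH-guai-1(10)-en-12,6α-olide (11β,13-dihydromicheliolide; 4R,5S,6S,7S,11S)
Conditions: p-TsOH·H2O (cat.), CH2Cl2, rt
Reagents that add atoms: none
Why: Brønsted acid activates the epoxide oxygen, the C1=C10 π bond attacks C5 from the side opposite the C5–O bond to form C1–C5, and the tertiary C10 cation then sheds H-1 to leave the tetrasubstituted C1=C10 alkene. The closest known reaction type is the acid-promoted transannular epoxide–alkene (cation–olefin) cyclization of 4,5-epoxygermacranolides to guaianolides. The five-membered ring (C1–C5) closes 5-exo with respect to the alkene and 5-endo with respect to the epoxide, and the seven-membered ring (C1, C5–C10) is closed by the same bond, 7-endo with respect to the alkene and 7-exo with respect to the epoxide. The single new stereocenter, C5, results from inversion at the epoxide carbon, which puts H-5 α and cis to the retained 4α-hydroxyl (5S), while C4, C6, C7 and C11 are not touched. Guaiane rather than eudesmane connectivity is needed and is secured because bonding through C1 leaves the charge on tertiary C10 (bonding through C10 would leave a secondary cation at C1) and because the trans-fused lactone holds the ring in the crown conformer in which C1 sits behind the C5–O bond. Proton loss toward C1 rather than C9 or C14 is favoured by the non-nucleophilic medium and by formation of the most substituted alkene.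

Step 3
Reactants: 3 4α-hydroxy-5αH,11βH-guai-1(10)-en-12,6α-olide; 4 mCPBA
Product: 5 1β,10β-epoxy-4α-hydroxy-5αH,11βH-guaian-12,6α-olide (1R,10S; epoxide oxygen trans to H-5)
Conditions: mCPBA, NaHCO3, CH2Cl2, 0 °C
Reagents that add atoms: mCPBA (3-chloroperoxybenzoic acid), OOC(=O)c1cccc(Cl)c1
Why: Prilezhaev epoxidation of the only alkene, which is electron-rich and tetrasubstituted, with the peracid expected on the β face (opposite H-5 and the C4 hydroxyl, by analogy with the 11(13)-dehydro analogue of 3), so that C1 (R) and C10 (S) are set together while the buffer protects the acid-labile epoxide.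

Step 4
Reactants: 5 1β,10β-epoxy-4α-hydroxy-5αH,11βH-guaian-12,6α-olide
Product: 6 1β,10β-epoxy-5αH,11βH-guai-3-en-12,6α-olide
Conditions: Martin sulfurane Ph2S[OC(CF3)2Ph]2, CH2Cl2, 0 °C to rt
Reagents that add atoms: none
Why: Martin sulfurane dehydration of the tertiary alcohol by anti elimination from the alkoxysulfonium ion, in which H-5 is cis to the leaving group and cannot be reached, so that only H-3β or a C15 hydrogen can leave and the Zaitsev preference for the endocyclic cyclopentene gives the C3=C4 alkene under neutral conditions that spare the epoxide; no stereocenter is formed.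

Step 5
Reactants: 6 1β,10β-epoxy-5αH,11βH-guai-3-en-12,6α-olide; 7 trimethylsilyl trifluoromethanesulfonate
Product: 8 10β-(trimethylsilyloxy)-11βH-guaia-1(5),3-dien-12,6α-olide (10S; cyclopentadiene with its CH2 at C2)
Conditions: TMSOTf, 2,6-lutidine, CH2Cl2, −78 to 0 °C
Reagents that add atoms: trimethylsilyl trifluoromethanesulfonate (TMSOTf), C[Si](C)(C)OS(=O)(=O)C(F)(F)F
Why: Silyl triflate–amine isomerization of an epoxide to an allyl silyl ether, in which O-silylation is followed by heterolysis of the C1–O bond and loss of the allylic, anti-periplanar H-5α (the exit that ends in a conjugated cyclopentadiene), whereas the C10–O bond is never broken, so C10 keeps its β oxygen (10S), and the weak hindered base leaves the lactone α-centre alone.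

Step 6
Reactants: 8 10β-(trimethylsilyloxy)-11βH-guaia-1(5),3-dien-12,6α-olide (two molecules)
Product: 10 bis(trimethylsilyl) ether of absinthin, via 2,4-diene silyl ether 9 (not isolated)
Conditions: neat, BHT (cat.), Ar, dark, 45 °C
Reagents that add atoms: none
Why: A reversible suprafacial [1,5]-sigmatropic hydrogen shift from C2 to C1 feeds 9, the only isomer that offers both an unhindered diene (C2=C3–C4=C5) and a cis-disubstituted dienophile (C2=C3), so by the Curtin–Hammett principle the mixture should drain through an endo Diels–Alder dimerization of 9 (cyclopentadiene-dimer pairing C2′–C2 and C5′–C3) in which both partners react on the α face that carries H-1, away from the C10 quaternary centre, which sets C2, C3, C2′ and C5′ and fixes C1 and C1′ as the 1α-H epimers, the epimer favoured because C10 (β) and C7 (α) then leave the planar C1–C5–C6 unit on opposite sides.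

Step 7
Reactants: 10 bis(trimethylsilyl) ether of absinthin
Product: 12 anabsinthin, via absinthin 11 (not isolated)
Conditions: p-TsOH·H2O, THF–H2O, rt to 40 °C
Reagents that add atoms: none
Why: Acid hydrolysis of both tertiary silyl ethers is followed by Markovnikov protonation of the trisubstituted norbornene alkene C3′=C4′ and capture of the tertiary C4′ cation by the C10′ hydroxyl held over it on the one-carbon bridge (intramolecular hydroalkoxylation closing a tetrahydrofuran), which sets C4′ by geometry, while the C10 hydroxyl of the other half stays free because its ether would be a strained 2-oxabicyclo[2.2.1]heptane.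

Compound list
1 | parthenolide (4α,5β-epoxygermacra-1(10)E,11(13)-dien-12,6α-olide; 4R,5R,6S,7S) | C/C1=C\CC[C@@]2(C)O[C@@H]2[C@H]3OC(=O)C(=C)[C@@H]3CC1 | starting material
2 | 11β,13-dihydroparthenolide (4α,5β-epoxy-11βH-germacr-1(10)E-en-12,6α-olide; 11S, C13 methyl α) | C/C1=C\CC[C@@]2(C)O[C@@H]2[C@H]3OC(=O)[C@@H](C)[C@@H]3CC1 | intermediate
3 | 4α-hydroxy-5αH,11βH-guai-1(10)-en-12,6α-olide (11β,13-dihydromicheliolide) | C[C@@]1(O)CCC2=C(C)CC[C@H]3[C@H](C)C(=O)O[C@@H]3[C@@H]12 | intermediate
4 | mCPBA (3-chloroperoxybenzoic acid) | OOC(=O)c1cccc(Cl)c1 | starting material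
5 | 1β,10β-epoxy-4α-hydroxy-5αH,11βH-guaian-12,6α-olide (1R,10S) | C[C@@]1(O)CC[C@]23O[C@@]2(C)CC[C@H]4[C@H](C)C(=O)O[C@@H]4[C@@H]13 | intermediate
6 | 1β,10β-epoxy-5αH,11βH-guai-3-en-12,6α-olide | CC1=CC[C@]23O[C@@]2(C)CC[C@H]4[C@H](C)C(=O)O[C@@H]4[C@@H]13 | intermediate
7 | trimethylsilyl trifluoromethanesulfonate (TMSOTf) | C[Si](C)(C)OS(=O)(=O)C(F)(F)F | starting material
8 | 10β-(trimethylsilyloxy)-11βH-guaia-1(5),3-dien-12,6α-olide (10S) | CC1=CCC2=C1[C@H]1OC(=O)[C@@H](C)[C@@H]1CC[C@]2(C)O[Si](C)(C)C | intermediate
9 | 10β-(trimethylsilyloxy)-1αH,11βH-guaia-2,4-dien-12,6α-olide (1R,10S; not isolated) | CC1=C2[C@H]3OC(=O)[C@@H](C)[C@@H]3CC[C@](C)(O[Si](C)(C)C)[C@@H]2C=C1 | intermediate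
10 | bis(trimethylsilyl) ether of absinthin (endo [4+2] dimer of 9: bonds C2′–C2 and C5′–C3, C1′ as one-carbon bridge, C3′=C4′ and C4=C5 alkenes, H-1 and H-1′ α, both C10 oxygens β and silylated) | CC1=C2[C@H]3OC(=O)[C@@H](C)[C@@H]3CC[C@](C)(O[Si](C)(C)C)[C@@H]2[C@H]2[C@H]3C=C(C)[C@@]4([C@H]5OC(=O)[C@@H](C)[C@@H]5CC[C@](C)(O[Si](C)(C)C)[C@H]34)[C@@H]12 | intermediate
11 | absinthin (the 10,10′-diol of 10; not isolated) | CC1=C2[C@H]3OC(=O)[C@@H](C)[C@@H]3CC[C@](C)(O)[C@@H]2[C@H]2[C@H]3C=C(C)[C@@]4([C@H]5OC(=O)[C@@H](C)[C@@H]5CC[C@](C)(O)[C@H]34)[C@@H]12 | intermediate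
12 | anabsinthin (C10′–O–C4′ ether of absinthin) | CC1=C2[C@H]3OC(=O)[C@@H](C)[C@@H]3CC[C@](C)(O)[C@@H]2[C@H]2[C@H]3C[C@]4(C)O[C@@]5(C)CC[C@H]6[C@H](C)C(=O)O[C@@H]6[C@@]4([C@@H]35)[C@@H]12 | target

Total step count: 7
Longest linear sequence: 7 steps (1 to 12; step 6 joins two molecules of the same intermediate)

Steps most likely to fail

Step 5. The silylated epoxide may ionize at C10–O instead of C1–O, or the β-silyloxy cation may undergo a 1,2-alkyl shift (Meinwald-type) instead of losing a proton. A second ionization of the allylic silyl ether toward a fulvene is also possible. Proton loss from C2 in place of C5 would be harmless, since it enters the same sigmatropic manifold. The fallback abandons the epoxide and takes the C10 oxygen from dioxygen. It sets out from 3. Burgess reagent (benzene, 50 °C) should remove the 4α-hydroxyl by syn elimination through the cis, allylic H-5α and give 11βH-guaia-1(10),4-dien-12,6α-olide F1. Photooxygenation (O2, tetraphenylporphyrin, visible light, CH2Cl2, −20 °C) is a Schenck ene reaction at the more electron-rich C1=C10 bond. Hydrogen is taken from C2, geminal to the vinyl substituent, so that oxygen ends on C10 and the diene stays conjugated, giving 10β-hydroperoxy-11βH-guaia-1,4-dien-12,6α-olide F2. PPh3 in the same flask reduces it to 10β-hydroxy-11βH-guaia-1,4-dien-12,6α-olide F3. TMSCl and imidazole in DMF give 10β-(trimethylsilyloxy)-11βH-guaia-1,4-dien-12,6α-olide F4, whose [1,5]-hydrogen shift from C3 to C2 under the conditions of step 6 comes back to the route at 8. In this variant the C10 configuration rests on the facial selectivity of oxygen attack on a planar diene, which the substrate does not clearly enforce, so the C10 epimers would have to be separated at F3.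

Step 6. The equilibrating cyclopentadiene isomers may pair wrongly and give constitutional isomers of the dimer. The 1β-H epimer may react, or the supply of 9 may be so slow that thermal loss of silanol takes over. The fallback gives up the protecting group and dimerizes the unprotected monomer, whose C10 substituent is smaller and can hydrogen-bond to the partner's lactone. It sets out from 8. Bu4NF buffered with AcOH (THF, 0 °C) should give 10β-hydroxy-11βH-guaia-1(5),3-dien-12,6α-olide F5. Kept neat at 40 °C under argon in base-washed glass, F5 should pass through 10β-hydroxy-1αH,11βH-guaia-2,4-dien-12,6α-olide F6 by the same [1,5]-shift and dimerize directly to absinthin. The fallback comes back to the route at 11, which is then isolated and carried through step 7 as the etherification alone.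

Step 4. Elimination may run toward the C15 methyl and give the exocyclic alkene, which cannot enter the cyclopentadiene manifold. The fallback changes the sense of elimination and the way the C1–O bond is activated. It sets out from 5. Burgess reagent (benzene, 50 °C) eliminates syn and can therefore reach H-5α, which the anti process cannot, to give the vinyl epoxide 1β,10β-epoxy-11βH-guai-4-en-12,6α-olide F7. In F7 the C1–O bond is allylic and is the only one that ionizes readily. TMSOTf and 2,6-lutidine (CH2Cl2, −78 °C) then open it to the C1–C5–C4 allyl cation, and loss of H-3 comes back to the route at 8, bypassing 6.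

Further compounds
F1 | step 5 | 11βH-guaia-1(10),4-dien-12,6α-olide | CC1=C2[C@H]3OC(=O)[C@@H](C)[C@@H]3CCC(C)=C2CC1
F2 | step 5 | 10β-hydroperoxy-11βH-guaia-1,4-dien-12,6α-olide | CC1=C2[C@H]3OC(=O)[C@@H](C)[C@@H]3CC[C@](C)(OO)C2=CC1
F3 | step 5 | 10β-hydroxy-11βH-guaia-1,4-dien-12,6α-olide | CC1=C2[C@H]3OC(=O)[C@@H](C)[C@@H]3CC[C@](C)(O)C2=CC1
F4 | step 5 | 10β-(trimethylsilyloxy)-11βH-guaia-1,4-dien-12,6α-olide | CC1=C2[C@H]3OC(=O)[C@@H](C)[C@@H]3CC[C@](C)(O[Si](C)(C)C)C2=CC1
F5 | step 6 | 10β-hydroxy-11βH-guaia-1(5),3-dien-12,6α-olide | CC1=CCC2=C1[C@H]1OC(=O)[C@@H](C)[C@@H]1CC[C@]2(C)O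
F6 | step 6 | 10β-hydroxy-1αH,11βH-guaia-2,4-dien-12,6α-olide | CC1=C2[C@H]3OC(=O)[C@@H](C)[C@@H]3CC[C@](C)(O)[C@@H]2C=C1
F7 | step 4 | 1β,10β-epoxy-11βH-guai-4-en-12,6α-olide | CC1=C2[C@H]3OC(=O)[C@@H](C)[C@@H]3CC[C@]4(C)O[C@@]42CC1
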